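Notation used below: prenyl = 3-methylbut-2-en-1-yl; MOM = methoxymethyl; "ring B aryl" = 2-methoxy-4-(methoxymethoxy)-3-prenylphenyl. Compound numbers are those of the steps and of the compound list.

## Analysis of the target

The target 25 is a 3-hydroxyisoflavanone. Its benzo ring A (C4a to C8a) is fused to the dihydropyranone ring C (O1, C2H2, C3, C4=O), and ring B is bonded through C1′ to C3. Ring A carries free hydroxyls at C5 and C7 with a prenyl group between them at C6; ring B carries a methoxy group at C2′, a prenyl group at C3′ and a hydroxyl at C4′. C3 is the only stereocentre: a quaternary carbinol carbon (OH, C1′, C2, C4) of R configuration. It is isolated, so it has to be set by an external chiral agent, and it can be neither corrected nor lost by enolisation. The sensitive groups are the two trisubstituted alkenes, each ortho to a phenol, and the tertiary benzylic α-ketol. Acid closes the prenylphenols to dimethylchromans and can dehydrate the ketol towards the isoflavone, base can trigger an acyloin shift, and electrophilic halogen, hydroboration and hydrogenation are excluded by the alkenes. The difficulties are the enantioselective construction of a fully substituted oxygenated carbon next to an ortho-substituted aryl group, the 6- versus 8-prenyl regiochemistry of ring A, and the need to keep every later step mild. The strategy rests on the two carbon arms of C3: C2 (CH2–O1) and C4 (C=O) are the same kind of carbon at different oxidation levels. Raising both to the carboxyl level makes C3 the prochiral central carbon of an aryl(hydroxy)malonate whose two ester groups are enantiotopic, and a hydrolase can tell them apart. A second useful feature is that ring A without C4 is a phenol with a mirror plane through its C1 and C4, so closure at either ortho carbon gives the 6-prenyl pattern.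

## Retrosynthetic reasoning

25 from 24. The last disconnection removes three acetal groups from O5, O7 and O4′. The phenols must be masked through all organolithium steps. MOM ethers are chosen because they also direct the two prenylations and do not migrate between phenoxides, as a silyl ether at O4′ could during the ether-forming step. The forward step has to free three phenols without closing them onto the prenyl groups.

24 from 21. The cut is at C4–C4a. It leaves the O1–C2 ether and C3 untouched, and C4 is the ester carbon that survives from the malonate. Ring A is made the nucleophile, from the carbon–iodine bond of 21 through alkoxide 22 and aryllithium 23. An acid-promoted acylation would expose two prenyl groups, three acetals and a tertiary α-hydroxy acid (which loses carbon monoxide readily once an acylium ion forms) to strong acid. The forward step needs halogen–metal exchange to outrun attack on the ester.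

21 from 12 and 19. The cut is at O1–C2. C2 is a primary carbon, so a phenoxide can be joined to it by SN2 without touching C3. The electrophile is tosylate 12, which reacts through glycidic ester 20. This is the convergent union of the two halves.

19 back to 13. Iodophenol 19 comes from the symmetric phenol 18, whose two ortho positions are identical and whose para position is blocked, so iodination can give only one isomer and the 6-prenyl pattern is fixed. The prenyl group of 18 is placed between two MOM ethers by directed lithiation of 15 (through 16 to 17); the third oxygen is masked as a silyl ether so that it can be freed alone. 15 comes from 14 and this from phloroglucinol 13.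

12 from 11 from 9. These are adjustments of the oxidation level of C2: the sulfonate comes from the primary alcohol 11, and 11 from the free carboxyl group of half ester 9 through mixed anhydride 10. The forward reduction must touch the acid only, leave the ester as the future C4, and spare the alkene.

9 from 8. This is the key disconnection. No skeletal bond is cut; one of the two enantiotopic ester groups of 8 is returned to the acid. The forward step must select one ester group and stop after one hydrolysis.

8 from 5 and 6. The cut is at C3–C1′. Diethyl ketomalonate 6 supplies C2, C3, C4 and the C3 oxygen as one symmetric piece, so the prochiral substrate is reached in a single bond formation. The forward step needs aryllithium 7 to add to the central ketone and not to the esters.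

5 from 2, 1 and 3. The prenyl group at C3′ is introduced between the two ring oxygens of 2 through aryllithium 4. The bromine is already in the right place in commercial 1 (para to the phenol oxygen, ortho to the methoxy group), so no electrophilic bromination is needed once an alkene is present, and no question of bromination regiochemistry arises.

## Alternatives that were turned down

Alternative 1: Ring A by [4+2] benzannulation.
- Disconnection: C8–C8a and C4a–C5, so ring A is assembled last on a preformed ring C.
- Forward key step: the bis(silyloxy)diene A3 adds across the C4a=C8a double bond of the enantiopure bromo-dihydropyranone A2. Expulsion of the bromide and of the methoxy group, with loss of the silyl groups, aromatises the new ring to A1, the 3,4′-bis-MOM ether of 25.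
- For it: the 5,7-dioxygenation and the C6 prenyl group are written into the diene, so the 6- versus 8-prenyl question never arises and ring A needs no protecting groups. On this point it is stronger than the chosen route, which spends five steps on 19.
- Against it: the dienophile is a vinylogous ester whose ring oxygen donates into the enone, so it is poorly matched to an electron-rich diene. If the first bond forms at C8a in a stepwise Mukaiyama–Michael manner, the resulting β-alkoxy enolate can expel O1 and open ring C. The diene has a fully substituted ketene acetal terminus and is hydrolytically fragile.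
- Comparison: the step does not create C3, so A2 must already be a single enantiomer, and an asymmetric construction of the same quaternary carbinol is still needed on top of the annulation. The chosen strategy sets C3 in its key step and builds ring A from an aromatic precursor by two-electron steps of known behaviour.

Alternative 2: Photo-Fries acyl shift.
- Disconnection: C4–C4a, made by moving the acyl group of the aryl glycidate A5 (built on phenol 18) from the phenolic oxygen to the ortho carbon.
- Forward key step: irradiation at 254 nm homolyses the aryl oxygen–acyl bond; recombination of the radical pair at the ortho carbon and tautomerisation give the ortho-hydroxyaryl ketone A4, whose phenol then opens the oxirane at its CH2 carbon to close ring C.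
- For it: the phenol is symmetric with its para position blocked, so one regioisomer results; no strong acid and no organolithium are needed; it is one step shorter than the iodination and cyclisation pair used here. On step count at this stage it is slightly stronger.
- Against it: the acyl radical sits on a carbon that is tertiary, benzylic and part of an oxirane, so loss of carbon monoxide to a stabilised radical competes with recombination in the solvent cage. The aryl ketone product and both prenyl alkenes absorb or react under the same light, which invites inner-filter effects and secondary photochemistry.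
- Comparison: C3 must again come from a separate asymmetric step. The chosen route passes through a glycidic ester of the same type (20) and forms C4–C4a by an ionic ring closure (step 13) whose chemoselectivity can be argued from rates of known elementary steps.

Alternative 3: Rhodium-catalysed arylation of an aryloxypyruvate.
- Disconnection: C3–C1′.
- Forward key step: the rhodium source A9, which is the ethene complex [RhCl(C2H4)2]2, is combined with a chiral diene ligand to give a complex of monovalent rhodium. This complex takes the aryl group from boronic acid A8 and adds it to the keto group of pyruvate A7, giving the tertiary alcohol A6.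
- For it: it needs only a catalytic amount of A9 and ligand, joins the two halves and sets C3 in one step. Both arms of C3 are already at the right oxidation level, so reduction and activation steps fall away. In step economy it is clearly stronger, by about four steps.
- Against it: A8 is an electron-rich, ortho-substituted boronic acid that is prone to protodeboronation and slow to insert. A7 is an enolisable, strongly electrophilic α-keto ester that can hydrate or self-condense under the basic aqueous conditions of transmetalation. Facial selectivity would have to come from differentiating an ester from an aryloxymethyl group with a hindered aryl–rhodium species, which is hard to predict.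
- Comparison: if the selectivity is incomplete nothing downstream can raise it, and A6 still needs the C4–C4a closure. The chosen strategy offers in return a substrate made in three steps and an enantioconvergent handle: either half ester can be led to the R series by choosing which carboxyl is reduced.

Key step: step 4

Assumption: the esterase is taken to cleave the pro-S ethoxycarbonyl group of 8, which gives the (R)-half ester 9; the sense has to be found by screening, and the fallback for step 4 covers the opposite outcome.

## Route

Step 1
Reactants: 1 4-bromo-3-methoxyphenol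
Product: 2 1-bromo-2-methoxy-4-(methoxymethoxy)benzene
Conditions: MOMCl (1.3 equiv), iPr2NEt (1.6 equiv), CH2Cl2, 0 °C to rt
Reagents that add atoms: chloromethyl methyl ether, COCCl
Why: O-Alkylation of the phenoxide by the α-chloro ether (Williamson-type acetal formation); the MOM ether is the ortho-directing group for step 2 and is stable to every basic and organometallic step that follows.

Step 2
Reactants: 2 1-bromo-2-methoxy-4-(methoxymethoxy)benzene; 3 prenyl bromide (1-bromo-3-methylbut-2-ene)
Product: 5 1-bromo-2-methoxy-4-(methoxymethoxy)-3-prenylbenzene, via aryllithium 4 (not isolated)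
Conditions: lithium 2,2,6,6-tetramethylpiperidide (1.2 equiv), THF, −78 °C, 1 h; CuBr·SMe2 (10 mol %), 3 (1.3 equiv), −78 to 0 °C
Reagents that add atoms: none
Why: Directed ortho-metalation: the hydrogen between OMe and OMOM is the most acidic on the ring and both oxygens hold the lithium; a hindered lithium amide deprotonates without attacking the carbon–bromine bond, and the anion is meta to bromine, so it cannot lose lithium bromide to an aryne. Copper-catalysed allylic substitution then joins the aryl carbon to the primary carbon of 3.

Step 3
Reactants: 5 1-bromo-2-methoxy-4-(methoxymethoxy)-3-prenylbenzene; 6 diethyl ketomalonate (diethyl 2-oxopropanedioate)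
Product: 8 diethyl 2-hydroxy-2-(ring B aryl)propanedioate, via aryllithium 7 (not isolated)
Conditions: n-BuLi (1.05 equiv), THF, −78 °C, 20 min; added by cannula to 6 (1.3 equiv), THF, −78 °C; AcOH (1.1 equiv), −78 °C
Reagents that add atoms: none
Why: Bromine–lithium exchange at −78 °C is faster than any deprotonation, and the aryllithium adds to the central keto group of the vicinal tricarbonyl compound, by far its most electrophilic carbonyl (1,2-addition of an organolithium to a ketone); inverse addition keeps the ketone in excess so the ester groups are spared. The carbinol carbon carries two identical ester groups and is not yet a stereocentre.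

Step 4
Reactants: 8 diethyl 2-hydroxy-2-(ring B aryl)propanedioate
Product: 9 (2R)-3-ethoxy-2-hydroxy-3-oxo-2-(ring B aryl)propanoic acid
Conditions: pig liver esterase (isoenzyme chosen by screening), 0.1 M KH2PO4/K2HPO4 buffer pH 7.5, DMSO (10 vol %), 30 °C, pH-stat with 1 M NaOH (1.0 equiv); then 1 M HCl to pH 3 at 0 °C, EtOAc
Reagents that add atoms: water, O
Why: The catalytic serine of the esterase (serine–histidine–carboxylate triad) adds to whichever of the two enantiotopic ethoxycarbonyl groups the binding pocket places at the oxyanion hole, the ethoxy group leaves, and water cleaves the acyl-enzyme to the carboxylate, which is charged and no longer a substrate, so the reaction stops at the half ester. The closest known reaction type is the pig liver esterase desymmetrisation of prochiral 2,2-disubstituted malonate diesters to quaternary half esters. No ring is closed. The new stereocentre C3 is controlled only by the enzyme, which distinguishes the flat, bulky aryl group from the small hydroxyl when it docks the substrate; hydrolysis of the pro-S ester gives (R)-9. The selectivity needed is between enantiotopic groups, and the substrate supports it by the large size difference between its two non-ester substituents and by having no other group that hydrolyses at pH 7.5. C3 is quaternary, so 9 cannot racemise by enolisation; decarboxylation is avoided by acidifying cold and using the acid at once.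

Step 5
Reactants: 9 (2R)-3-ethoxy-2-hydroxy-3-oxo-2-(ring B aryl)propanoic acid
Product: 11 ethyl (2R)-2,3-dihydroxy-2-(ring B aryl)propanoate, via mixed anhydride 10 (not isolated)
Conditions: i-BuOCOCl (1.05 equiv), N-methylmorpholine (1.05 equiv), THF, −15 °C, 15 min; NaBH4 (2.5 equiv), H2O, −15 to 0 °C, 20 min
Reagents that add atoms: none
Why: Mixed carbonic anhydride activation followed by borohydride reduction converts only the free acid into CH2OH: NaBH4 does not reduce the ethyl ester in this time and temperature window, and it leaves the prenyl alkene alone, which a hydroborating reductant would not. No bond to C3 is touched; the acid arm becomes C2 and the ester arm is kept as C4, the assignment that leads to the R target.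

Step 6
Reactants: 11 ethyl (2R)-2,3-dihydroxy-2-(ring B aryl)propanoate
Product: 12 ethyl (2R)-2-hydroxy-2-(ring B aryl)-3-(tosyloxy)propanoate
Conditions: TsCl (1.15 equiv), Et3N (2.0 equiv), DMAP (5 mol %), CH2Cl2, 0 °C
Reagents that add atoms: 4-methylbenzenesulfonyl chloride, Cc1ccc(cc1)S(Cl)(=O)=O
Why: Sulfonylation distinguishes the primary from the hindered tertiary hydroxyl; any early closure to epoxide 20 is harmless because 20 is the reacting species in step 12.

Step 7
Reactants: 13 phloroglucinol (benzene-1,3,5-triol)
Product: 14 3,5-bis(methoxymethoxy)phenol
Conditions: MOMCl (2.0 equiv), iPr2NEt (2.2 equiv), DMF, 0 °C to rt; chromatography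
Reagents that add atoms: chloromethyl methyl ether, COCCl
Why: Statistical O-alkylation of a threefold symmetric triol; the mono-, bis- and tris-ethers differ by one free hydroxyl each and should separate readily, and the unwanted ethers can be returned to 13 by acid hydrolysis.

Step 8
Reactants: 14 3,5-bis(methoxymethoxy)phenol
Product: 15 [3,5-bis(methoxymethoxy)phenoxy]tri(propan-2-yl)silane
Conditions: i-Pr3SiCl (1.2 equiv), imidazole (2.0 equiv), DMF, rt
Reagents that add atoms: chlorotri(propan-2-yl)silane, CC(C)[Si](Cl)(C(C)C)C(C)C
Why: Silylation of the remaining phenol; the bulky silyl ether does not direct lithiation, shields its own ortho positions, and can later be removed by fluoride without touching the MOM groups.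

Step 9
Reactants: 15 [3,5-bis(methoxymethoxy)phenoxy]tri(propan-2-yl)silane; 3 prenyl bromide
Product: 17 [3,5-bis(methoxymethoxy)-4-prenylphenoxy]tri(propan-2-yl)silane, via aryllithium 16 (not isolated)
Conditions: n-BuLi (1.15 equiv), THF, 0 °C, 1 h; CuBr·SMe2 (10 mol %), 3 (1.3 equiv), −78 to 0 °C
Reagents that add atoms: none
Why: Directed ortho-metalation at the one position flanked by two MOM ethers, followed by copper-catalysed allylation as in step 2; the lithium is para to the silyloxy group, so no silyl shift from oxygen to carbon is possible.

Step 10
Reactants: 17 [3,5-bis(methoxymethoxy)-4-prenylphenoxy]tri(propan-2-yl)silane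
Product: 18 3,5-bis(methoxymethoxy)-4-prenylphenol
Conditions: Bu4NF (1.1 equiv), AcOH (1.1 equiv), THF, 0 °C
Reagents that add atoms: none
Why: Fluoride cleaves the silicon–oxygen bond of the aryl silyl ether while acetals and alkene are inert; 18 has a mirror plane through C1 and C4, so its two ortho positions are equivalent.

Step 11
Reactants: 18 3,5-bis(methoxymethoxy)-4-prenylphenol
Product: 19 2-iodo-3,5-bis(methoxymethoxy)-4-prenylphenol
Conditions: N-iodosuccinimide (1.0 equiv), CH2Cl2, −78 to −40 °C, dark
Reagents that add atoms: N-iodosuccinimide, O=C1CCC(=O)N1I
Why: Electrophilic aromatic iodination ortho to the free hydroxyl of a phloroglucinol-type ring should be much faster than attack on the isolated alkene, whose neighbouring oxygens are capped and cannot trap an iodonium ion. The para position is blocked and the two ortho positions are identical, so only over-iodination has to be held back by stoichiometry and temperature.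

Step 12
Reactants: 12 ethyl (2R)-2-hydroxy-2-(ring B aryl)-3-(tosyloxy)propanoate; 19 2-iodo-3,5-bis(methoxymethoxy)-4-prenylphenol
Product: 21 ethyl (2R)-2-hydroxy-3-[2-iodo-3,5-bis(methoxymethoxy)-4-prenylphenoxy]-2-(ring B aryl)propanoate, via glycidic ester 20 (not isolated)
Conditions: Cs2CO3 (2.0 equiv), DMF, rt 1 h, then 50 °C
Reagents that add atoms: none
Why: The tertiary alkoxide displaces the neighbouring tosylate (3-exo-tet, intramolecular Williamson reaction) and the phenoxide of 19 opens the 2,2-disubstituted oxirane at its CH2 carbon by SN2. Both events take place at C2, so the C3–O bond and the configuration of C3 are untouched.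

Step 13
Reactants: 21 ethyl (2R)-2-hydroxy-3-[2-iodo-3,5-bis(methoxymethoxy)-4-prenylphenoxy]-2-(ring B aryl)propanoate
Product: 24 (3R)-3-hydroxy-5,7-bis(methoxymethoxy)-6-prenyl-3-(ring B aryl)chroman-4-one, via lithium alkoxide 22 (not isolated), via aryllithium 23 (not isolated)
Conditions: MeLi (1.0 equiv), THF, −78 °C; t-BuLi (2.05 equiv), −78 °C, then to −20 °C; AcOH (2.5 equiv), −78 °C
Reagents that add atoms: none
Why: Parham cyclisation: iodine–lithium exchange at −78 °C outruns addition of the alkyllithium to the ester, and the aryllithium, held between two ether oxygens, attacks the ester carbonyl intramolecularly (6-exo-trig) to close ring C at C4–C4a with loss of the ethoxy group. The hydroxyl is deprotonated first so that it cannot quench the aryl anion, and the ketone formed is shielded from a second addition by two ortho substituents and the quaternary C3.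

Step 14
Reactants: 24 (3R)-3-hydroxy-5,7-bis(methoxymethoxy)-6-prenyl-3-(ring B aryl)chroman-4-one
Product: 25 (3R)-3,5,7-trihydroxy-3-(4-hydroxy-2-methoxy-3-prenylphenyl)-6-prenylchroman-4-one
Conditions: HCl (1 M) in MeOH, 25 to 40 °C, stopped as soon as the last acetal is cleaved
Reagents that add atoms: none
Why: Acid-catalysed acetal exchange with methanol removes the three MOM ethers, the chelated one at O5 first; dilute acid at mild temperature is the established compromise for freeing prenylated phenols without closing them onto the alkene, and C3 has no pathway for epimerisation.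

## Compound list

1 | 4-bromo-3-methoxyphenol | COc1cc(O)ccc1Br | starting material
2 | 1-bromo-2-methoxy-4-(methoxymethoxy)benzene | COCOc1ccc(Br)c(OC)c1 | intermediate
3 | prenyl bromide (1-bromo-3-methylbut-2-ene) | CC(C)=CCBr | starting material
4 | [3-bromo-2-methoxy-6-(methoxymethoxy)phenyl]lithium | COCOc1ccc(Br)c(OC)c1[Li] | intermediate (not isolated)
5 | 1-bromo-2-methoxy-4-(methoxymethoxy)-3-(3-methylbut-2-en-1-yl)benzene | COCOc1ccc(Br)c(OC)c1CC=C(C)C | intermediate
6 | diethyl ketomalonate (diethyl 2-oxopropanedioate) | CCOC(=O)C(=O)C(=O)OCC | starting material
7 | [2-methoxy-4-(methoxymethoxy)-3-(3-methylbut-2-en-1-yl)phenyl]lithium | COCOc1ccc([Li])c(OC)c1CC=C(C)C | intermediate (not isolated)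
8 | diethyl 2-hydroxy-2-[2-methoxy-4-(methoxymethoxy)-3-(3-methylbut-2-en-1-yl)phenyl]propanedioate | CCOC(=O)C(O)(C(=O)OCC)c1ccc(OCOC)c(CC=C(C)C)c1OC | intermediate
9 | (2R)-3-ethoxy-2-hydroxy-2-[2-methoxy-4-(methoxymethoxy)-3-(3-methylbut-2-en-1-yl)phenyl]-3-oxopropanoic acid | COc1c([C@@](C(=O)OCC)(O)C(=O)O)ccc(OCOC)c1CC=C(C)C | intermediate
10 | mixed isobutyl carbonic anhydride of 9 (same spatial arrangement at C3) | COc1c([C@@](C(=O)OCC)(O)C(=O)OC(=O)OCC(C)C)ccc(OCOC)c1CC=C(C)C | intermediate (not isolated)
11 | ethyl (2R)-2,3-dihydroxy-2-[2-methoxy-4-(methoxymethoxy)-3-(3-methylbut-2-en-1-yl)phenyl]propanoate | COc1c([C@@](C(=O)OCC)(O)CO)ccc(OCOC)c1CC=C(C)C | intermediate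
12 | ethyl (2R)-2-hydroxy-2-[2-methoxy-4-(methoxymethoxy)-3-(3-methylbut-2-en-1-yl)phenyl]-3-[(4-methylbenzenesulfonyl)oxy]propanoate | COc1c([C@@](C(=O)OCC)(O)COS(=O)(=O)c2ccc(C)cc2)ccc(OCOC)c1CC=C(C)C | intermediate
13 | phloroglucinol (benzene-1,3,5-triol) | Oc1cc(O)cc(O)c1 | starting material
14 | 3,5-bis(methoxymethoxy)phenol | COCOc1cc(O)cc(OCOC)c1 | intermediate
15 | [3,5-bis(methoxymethoxy)phenoxy]tri(propan-2-yl)silane | COCOc1cc(O[Si](C(C)C)(C(C)C)C(C)C)cc(OCOC)c1 | intermediate
16 | [2,6-bis(methoxymethoxy)-4-{[tri(propan-2-yl)silyl]oxy}phenyl]lithium | COCOc1cc(O[Si](C(C)C)(C(C)C)C(C)C)cc(OCOC)c1[Li] | intermediate (not isolated)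
17 | [3,5-bis(methoxymethoxy)-4-(3-methylbut-2-en-1-yl)phenoxy]tri(propan-2-yl)silane | COCOc1cc(O[Si](C(C)C)(C(C)C)C(C)C)cc(OCOC)c1CC=C(C)C | intermediate
18 | 3,5-bis(methoxymethoxy)-4-(3-methylbut-2-en-1-yl)phenol | COCOc1cc(O)cc(OCOC)c1CC=C(C)C | intermediate
19 | 2-iodo-3,5-bis(methoxymethoxy)-4-(3-methylbut-2-en-1-yl)phenol | COCOc1cc(O)c(I)c(OCOC)c1CC=C(C)C | intermediate
20 | ethyl (2R)-2-[2-methoxy-4-(methoxymethoxy)-3-(3-methylbut-2-en-1-yl)phenyl]oxirane-2-carboxylate | COc1c([C@@](C(=O)OCC)(O2)C2)ccc(OCOC)c1CC=C(C)C | intermediate (not isolated)
21 | ethyl (2R)-2-hydroxy-3-[2-iodo-3,5-bis(methoxymethoxy)-4-(3-methylbut-2-en-1-yl)phenoxy]-2-[2-methoxy-4-(methoxymethoxy)-3-(3-methylbut-2-en-1-yl)phenyl]propanoate | COc1c([C@@](C(=O)OCC)(O)COc2cc(OCOC)c(CC=C(C)C)c(OCOC)c2I)ccc(OCOC)c1CC=C(C)C | intermediate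
22 | lithium alkoxide of 21 (tertiary O–Li) | COc1c([C@@](C(=O)OCC)(O[Li])COc2cc(OCOC)c(CC=C(C)C)c(OCOC)c2I)ccc(OCOC)c1CC=C(C)C | intermediate (not isolated)
23 | ring A aryllithium derived from 22 (lithium in place of iodine) | COc1c([C@@](C(=O)OCC)(O[Li])COc2cc(OCOC)c(CC=C(C)C)c(OCOC)c2[Li])ccc(OCOC)c1CC=C(C)C | intermediate (not isolated)
24 | (3R)-3-hydroxy-3-[2-methoxy-4-(methoxymethoxy)-3-(3-methylbut-2-en-1-yl)phenyl]-5,7-bis(methoxymethoxy)-6-(3-methylbut-2-en-1-yl)-2,3-dihydro-4H-chromen-4-one | COc1c([C@@]2(O)COc3cc(OCOC)c(CC=C(C)C)c(OCOC)c3C2=O)ccc(OCOC)c1CC=C(C)C | intermediate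
25 | (3R)-3,5,7-trihydroxy-3-[4-hydroxy-2-methoxy-3-(3-methylbut-2-en-1-yl)phenyl]-6-(3-methylbut-2-en-1-yl)-2,3-dihydro-4H-chromen-4-one | COc1c([C@@]2(O)COc3cc(O)c(CC=C(C)C)c(O)c3C2=O)ccc(O)c1CC=C(C)C | target

## Step count and least certain steps

Total: 14 steps. Longest linear sequence: 9 steps (steps 1 to 6, then 12 to 14); the ring A branch (steps 7 to 11) joins at step 12.

Key step (step 4). The ortho-methoxy, prenyl-bearing aryl group may fit the active site poorly, so that turnover is slow, or the enzyme may discriminate the two ester groups weakly or in the opposite sense. The fallback sets out from 8. Monosaponification with KOH (1.0 equiv) in EtOH at 0 °C should give the racemic half ester F1. Preparative chromatography on a chiral stationary phase separates it into 9, which re-enters at step 5, and the (S)-half ester F2. F2 is reduced at its ester group with LiBH4 in THF (the lithium carboxylate is inert) to the dihydroxy acid F3, and ethylation of the carboxylate of F3 with EtI and KHCO3 in DMF comes back to the route at 11. Both antipodes therefore converge on 11, and the same sequence from F2 through F3 to 11 is used if an esterase delivers F2 selectively.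

Step 13. The aryl anion may be protonated before it cyclises, or the alkyllithium may attack the ester, leaving open-chain material. The fallback changes the polarity of the ring closure and sets out from 12 and 18. Cs2CO3 in DMF should join them to the iodine-free ether F4, and LiOH in THF/H2O then gives the acid F5. Trifluoroacetic anhydride in CH2Cl2 at 0 °C forms the mixed anhydride, which acylates ring A at either of its two equivalent ortho positions (intramolecular Friedel–Crafts acylation) and at the same time esterifies the tertiary hydroxyl, giving the trifluoroacetate F6. K2CO3 in MeOH removes that ester and the sequence comes back to the route at 24. This variant is held in reserve because it exposes acetals and alkenes to trifluoroacetic acid.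

Step 5. Hydride may attack the carbonate carbonyl of the hindered mixed anhydride and return the acid, the α-hydroxy ester may be reduced further, or the half ester may lose carbon dioxide on handling. The fallback sets out from 9. EtSH, EDC hydrochloride and DMAP (5 mol %) in CH2Cl2 should give the S-ethyl thioester F7, which Et3SiH with Pd/C (5 mol %) in acetone (Fukuyama reduction) converts into the aldehyde F8. NaBH4 in EtOH at −40 °C then reduces only the aldehyde and comes back to the route at 11.

Step 14. The freed phenols may add to the prenyl double bonds under acid, or the tertiary alcohol may be lost by dehydration before the last acetal is cleaved. The fallback avoids protic acid and sets out from 24. Et3SiOTf (excess) with 2,2′-bipyridyl in CH2Cl2 at 0 °C to rt converts the aryl acetals through N-(methoxymethyl)bipyridinium salts into aryl silyl ethers and silylates the tertiary hydroxyl as well, giving the tetrakis(triethylsilyl) ether F9. HF·pyridine buffered with pyridine in THF at 0 °C removes all four silyl groups and comes back to the route at 25.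

Step 2. Deprotonation may be incomplete, or may compete at the position next to bromine with loss of lithium bromide and aryne formation. The fallback takes the bromine off the ring during the metalation and sets out from 2. n-BuLi and then Me3SiCl should give the arylsilane F10, and n-BuLi in THF at 0 °C followed by CuBr·SMe2 (10 mol %) and 3 gives the prenylated arylsilane F11. N-Bromosuccinimide in MeCN at 0 °C replaces the silyl group by bromine (ipso-bromodesilylation) and comes back to the route at 5.

## Further compounds

F1 | step 4 | racemic 3-ethoxy-2-hydroxy-2-[2-methoxy-4-(methoxymethoxy)-3-(3-methylbut-2-en-1-yl)phenyl]-3-oxopropanoic acid | CCOC(=O)C(O)(C(=O)O)c1ccc(OCOC)c(CC=C(C)C)c1OC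
F2 | step 4 | (2S)-3-ethoxy-2-hydroxy-2-[2-methoxy-4-(methoxymethoxy)-3-(3-methylbut-2-en-1-yl)phenyl]-3-oxopropanoic acid | COc1c([C@](C(=O)OCC)(O)C(=O)O)ccc(OCOC)c1CC=C(C)C
F3 | step 4 | (2R)-2,3-dihydroxy-2-[2-methoxy-4-(methoxymethoxy)-3-(3-methylbut-2-en-1-yl)phenyl]propanoic acid | COc1c([C@](CO)(O)C(=O)O)ccc(OCOC)c1CC=C(C)C
F4 | step 13 | ethyl (2R)-3-[3,5-bis(methoxymethoxy)-4-(3-methylbut-2-en-1-yl)phenoxy]-2-hydroxy-2-[2-methoxy-4-(methoxymethoxy)-3-(3-methylbut-2-en-1-yl)phenyl]propanoate | COc1c([C@@](C(=O)OCC)(O)COc2cc(OCOC)c(CC=C(C)C)c(OCOC)c2)ccc(OCOC)c1CC=C(C)C
F5 | step 13 | (2R)-3-[3,5-bis(methoxymethoxy)-4-(3-methylbut-2-en-1-yl)phenoxy]-2-hydroxy-2-[2-methoxy-4-(methoxymethoxy)-3-(3-methylbut-2-en-1-yl)phenyl]propanoic acid | COc1c([C@@](C(=O)O)(O)COc2cc(OCOC)c(CC=C(C)C)c(OCOC)c2)ccc(OCOC)c1CC=C(C)C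
F6 | step 13 | 3-O-trifluoroacetate of 24 | COc1c([C@@]2(OC(=O)C(F)(F)F)COc3cc(OCOC)c(CC=C(C)C)c(OCOC)c3C2=O)ccc(OCOC)c1CC=C(C)C
F7 | step 5 | ethyl 3-(ethylsulfanyl)-2-hydroxy-2-[2-methoxy-4-(methoxymethoxy)-3-(3-methylbut-2-en-1-yl)phenyl]-3-oxopropanoate (S-ethyl thioester of 9, same spatial arrangement at C3) | COc1c([C@@](C(=O)OCC)(O)C(=O)SCC)ccc(OCOC)c1CC=C(C)C
F8 | step 5 | ethyl 2-hydroxy-2-[2-methoxy-4-(methoxymethoxy)-3-(3-methylbut-2-en-1-yl)phenyl]-3-oxopropanoate (aldehyde from 9, same spatial arrangement at C3) | COc1c([C@@](C(=O)OCC)(O)C=O)ccc(OCOC)c1CC=C(C)C
F9 | step 14 | 3,5,7,4′-tetrakis-O-(triethylsilyl) ether of 25 | COc1c([C@@]2(O[Si](CC)(CC)CC)COc3cc(O[Si](CC)(CC)CC)c(CC=C(C)C)c(O[Si](CC)(CC)CC)c3C2=O)ccc(O[Si](CC)(CC)CC)c1CC=C(C)C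
F10 | step 2 | [2-methoxy-4-(methoxymethoxy)phenyl]trimethylsilane | COCOc1ccc([Si](C)(C)C)c(OC)c1
F11 | step 2 | [2-methoxy-4-(methoxymethoxy)-3-(3-methylbut-2-en-1-yl)phenyl]trimethylsilane | COCOc1ccc([Si](C)(C)C)c(OC)c1CC=C(C)C
A1 | alternative 1 | 3,4′-bis-O-(methoxymethyl) ether of 25 | COc1c([C@@]2(OCOC)COc3cc(O)c(CC=C(C)C)c(O)c3C2=O)ccc(OCOC)c1CC=C(C)C
A2 | alternative 1 | 5-bromo-3-(methoxymethoxy)-3-[2-methoxy-4-(methoxymethoxy)-3-(3-methylbut-2-en-1-yl)phenyl]-2,3-dihydro-4H-pyran-4-one, single enantiomer | COc1c([C@@]2(OCOC)COC=C(Br)C2=O)ccc(OCOC)c1CC=C(C)C
A3 | alternative 1 | 1-methoxy-2-(3-methylbut-2-en-1-yl)-1,3-bis(trimethylsilyloxy)buta-1,3-diene | COC(O[Si](C)(C)C)=C(CC=C(C)C)C(=C)O[Si](C)(C)C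
A4 | alternative 2 | [2-hydroxy-4,6-bis(methoxymethoxy)-5-(3-methylbut-2-en-1-yl)phenyl] {2-[2-methoxy-4-(methoxymethoxy)-3-(3-methylbut-2-en-1-yl)phenyl]oxiran-2-yl} ketone, single enantiomer | COc1c([C@]2(C(=O)c3c(O)cc(OCOC)c(CC=C(C)C)c3OCOC)CO2)ccc(OCOC)c1CC=C(C)C
A5 | alternative 2 | 3,5-bis(methoxymethoxy)-4-(3-methylbut-2-en-1-yl)phenyl 2-[2-methoxy-4-(methoxymethoxy)-3-(3-methylbut-2-en-1-yl)phenyl]oxirane-2-carboxylate, single enantiomer | COc1c([C@]2(C(=O)Oc3cc(OCOC)c(CC=C(C)C)c(OCOC)c3)CO2)ccc(OCOC)c1CC=C(C)C
A6 | alternative 3 | methyl (2R)-3-[3,5-bis(methoxymethoxy)-4-(3-methylbut-2-en-1-yl)phenoxy]-2-hydroxy-2-[2-methoxy-3-(3-methylbut-2-en-1-yl)-4-{[tri(propan-2-yl)silyl]oxy}phenyl]propanoate | COc1c([C@@](C(=O)OC)(O)COc2cc(OCOC)c(CC=C(C)C)c(OCOC)c2)ccc(O[Si](C(C)C)(C(C)C)C(C)C)c1CC=C(C)C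
A7 | alternative 3 | methyl 3-[3,5-bis(methoxymethoxy)-4-(3-methylbut-2-en-1-yl)phenoxy]-2-oxopropanoate | COC(=O)C(=O)COc1cc(OCOC)c(CC=C(C)C)c(OCOC)c1
A8 | alternative 3 | [2-methoxy-3-(3-methylbut-2-en-1-yl)-4-{[tri(propan-2-yl)silyl]oxy}phenyl]boronic acid | COc1c(B(O)O)ccc(O[Si](C(C)C)(C(C)C)C(C)C)c1CC=C(C)C
A9 | alternative 3 | di-μ-chlorotetrakis(ethene)dirhodium, [RhCl(C2H4)2]2 | C=C.C=C.C=C.C=C.[Cl-].[Cl-].[Rh+].[Rh+]
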